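**Retrosynthetic overview** (guaiane numbering: cyclopentane C1–C5; seven-membered ring C1, C5–C10; C14 on C10, C15 on C4, C11 with its two methyls on C7, ester oxygen on C8)
1. Target ⇒ C8–O acyl bond: phenol-silylated ferulic acid plus guai-1(10)-ene-8,11-diol.
2. Diol ⇒ 11-hydroxy-8-ketone ⇒ 7,11-epoxy-8-ketone ⇒ 7(11)-en-8-ol: C11–OH and C7–H come from reductive epoxide opening, C8 from a hydroxyl-directed reduction.
3. C4–H ⇒ C4–OH: anti elimination, then H2 on the face away from C6.
4. Key disconnection: the fusion bond C1–C5 is the only bond separating the cyclopentane (C1–C5) and the cycloheptene (C1, C5–C10) from a ten-membered ring that already carries C1=C10, C14, C15, the C8 oxygen and C11. It is made by transannular attack of C1 on C5 of a (4R,5R)-4,5-epoxide, so both rings form in one step from the macrocycle.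
5. Epoxide precursor ⇒ germacrone: Shi epoxidation at C4=C5, C8 reduction, silylation.

Key step: step 4

Assumption: the borohydride reduction of the epoxy ketone is drawn as giving the (8S)-alcohol; C8 is re-oxidised later, so the 8-epimer would run through the same operations and converge at the 11-hydroxy-8-ketone.

**Step 1**
Reactants: 1 germacrone
Product: 2 (4R,5R)-4,5-epoxygermacra-1(10)E,7(11)-dien-8-one
Conditions: D-fructose-derived Shi ketone (1,2:4,5-di-O-isopropylidene-β-D-erythro-2,3-hexodiulo-2,6-pyranose, 0.3 equiv), Oxone (KHSO5), K2CO3, Bu4NHSO4, MeCN/CH2(OMe)2, aq. Na2B4O7 buffer, pH 10.5, 0 °C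
Reagents that add atoms: Oxone (potassium peroxymonosulfate, KHSO5), [K+].[O-]S(=O)(=O)OO
Why: Shi asymmetric epoxidation, in which the chiral dioxirane transfers oxygen through a spiro transition state to the outer face of the electron-rich E-trisubstituted C4=C5 alkene, expected to react ahead of C1=C10 (inductively deactivated as the β,γ-alkene of the C8 ketone) and of the electron-poor C7=C11 enone alkene; the D-fructose-derived ketone, which gives (R,R)-epoxides from E-trisubstituted alkenes, sets C4 and C5 together as 4R,5R, and any C1=C10 epoxide would be removed by chromatography.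

**Step 2**
Reactants: 2 (4R,5R)-4,5-epoxygermacra-1(10)E,7(11)-dien-8-one
Product: 3 (4R,5R,8S)-4,5-epoxygermacra-1(10)E,7(11)-dien-8-ol
Conditions: NaBH4, MeOH, 0 °C
Reagents that add atoms: none
Why: Borohydride 1,2-reduction of the twisted enone, whose fully substituted C11 blocks conjugate hydride addition, with hydride entering C8 from the outer face of the macrocycle; the new C8 centre is temporary, and the basic medium leaves the epoxide closed.

**Step 3**
Reactants: 3 (4R,5R,8S)-4,5-epoxygermacra-1(10)E,7(11)-dien-8-ol
Product: 4 (4R,5R,8S)-8-(tert-butyldimethylsilyloxy)-4,5-epoxygermacra-1(10)E,7(11)-diene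
Conditions: TBSCl, imidazole, DMAP (cat.), DMF, rt
Reagents that add atoms: tert-butyldimethylsilyl chloride (TBSCl), CC(C)(C)[Si](C)(C)Cl
Why: Imidazole-mediated silylation of the secondary allylic alcohol, chosen over a silyl triflate so that no Lewis acid reaches the epoxide; no stereocentre changes, and the ether keeps the C8 oxygen from opening the epoxide in step 4.

**Step 4**
Reactants: 4 (4R,5R,8S)-8-(tert-butyldimethylsilyloxy)-4,5-epoxygermacra-1(10)E,7(11)-diene
Product: 5 (4R,5R,8S)-8-(tert-butyldimethylsilyloxy)guaia-1(10),7(11)-dien-4-ol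
Conditions: BF3·OEt2 (0.5 equiv), CH2Cl2, −78 → −30 °C; then Et3N, aq. NaHCO3
Reagents that add atoms: none
Why: BF3 coordinates the epoxide oxygen and, with the cyclodecene in its crossed crown conformation, the C1=C10 π bond attacks C5 from inside the ring, anti to the departing oxygen, in a transannular cation–alkene cyclisation; the tertiary C10 cation then loses H1, and isomers formed by reversible proton loss should drain to the same tetrasubstituted C1=C10 alkene. The closest known reaction type is the acid-mediated conversion of germacrane 4,5-epoxides into 4-hydroxyguai-1(10)-enes (germacranolide to guaianolide). The single new bond C1–C5 closes both rings: the cyclopentane C1–C5 by a 5-exo attack with respect to the alkene (C10 stays outside that ring), and the cycloheptene C1, C5–C10 as the 7-endo remainder of the ten-membered ring. C5 is the new stereocentre and is formed with inversion of the epoxide carbon, so its configuration (5R), the cis relation of H5 to the retained C4 hydroxyl and the cis relation of the C4 methyl to C6 all come from the trans-epoxide of step 1; no other centre is created because C1 returns to sp2. The step needs bonding of C1 and not C10 to C5 (secured by Markovnikov development of the tertiary C10 cation; attack on C4 would need a four-membered ring), anti opening at C5 (the epoxide oxygen lies on the outer face), and proton loss from C1 rather than C9 or C14 (the tetrasubstituted alkene is the thermodynamic position and there is no enolisable C8 carbonyl to pull the proton from C9). The silyl ether also stops the C8 oxygen from capturing C5.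

**Step 5**
Reactants: 5 (4R,5R,8S)-8-(tert-butyldimethylsilyloxy)guaia-1(10),7(11)-dien-4-ol
Product: 7 (5S,8S)-8-(tert-butyldimethylsilyloxy)guaia-1(10),3,7(11)-triene, via C4 chlorosulfite 6 (not isolated)
Conditions: SOCl2, pyridine, CH2Cl2, −40 → 0 °C
Reagents that add atoms: none
Why: Dehydration by pyridine-mediated anti E2 elimination of the chlorosulfite, in which H5 is syn to the leaving group and cannot be removed, so the conjugated 1(10),4-diene is avoided and the proton is taken from C3 to give the endocyclic trisubstituted alkene; C5 is untouched, and elimination toward C15 instead would lead to the same C4 centre in step 6.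

**Step 6**
Reactants: 7 (5S,8S)-8-(tert-butyldimethylsilyloxy)guaia-1(10),3,7(11)-triene
Product: 8 (4S,5S,8S)-8-(tert-butyldimethylsilyloxy)guaia-1(10),7(11)-diene
Conditions: H2 (4 atm), RhCl(PPh3)3 (10 mol%), benzene/EtOH, rt
Reagents that add atoms: none
Why: Homogeneous hydrogenation with RhCl(PPh3)3, which reduces the trisubstituted cyclopentene but not the tetrasubstituted C1=C10 and C7=C11 alkenes, adds H2 syn on the face of H5, away from C6 on the neighbouring C5, so H4 ends cis to H5 and the C4 methyl cis to C6 (4S).

**Step 7**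
Reactants: 8 (4S,5S,8S)-8-(tert-butyldimethylsilyloxy)guaia-1(10),7(11)-diene
Product: 9 (4S,5S,8S)-guaia-1(10),7(11)-dien-8-ol
Conditions: Bu4NF, THF, rt → 45 °C
Reagents that add atoms: none
Why: Fluoride cleavage of the silyl ether, driven by Si–F bond formation, frees the C8 allylic alcohol without touching the alkenes or any stereocentre.

**Step 8**
Reactants: 9 (4S,5S,8S)-guaia-1(10),7(11)-dien-8-ol
Product: 10 (4S,5S,7R,8S)-7,11-epoxyguai-1(10)-en-8-ol
Conditions: VO(acac)2 (5 mol%), t-BuOOH (1.2 equiv), CH2Cl2, 0 °C
Reagents that add atoms: tert-butyl hydroperoxide, CC(C)(C)OO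
Why: Hydroxyl-directed epoxidation, in which the vanadium alkoxide–alkylperoxide complex delivers oxygen to the allylic C7=C11 alkene syn to the C8 hydroxyl, much faster than to the homoallylic C1=C10 alkene; C7 is thereby set syn to the C8 oxygen, a configuration that is erased in step 10.

**Step 9**
Reactants: 10 (4S,5S,7R,8S)-7,11-epoxyguai-1(10)-en-8-ol
Product: 11 (4S,5S,7S)-7,11-epoxyguai-1(10)-en-8-one
Conditions: Dess–Martin periodinane, NaHCO3, CH2Cl2, 0 °C → rt
Reagents that add atoms: none
Why: Dess–Martin oxidation of the secondary alcohol under bicarbonate buffer gives the α,β-epoxy ketone without acid or base strong enough to open the epoxide or move the β,γ-alkene C1=C10 into conjugation.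

**Step 10**
Reactants: 11 (4S,5S,7S)-7,11-epoxyguai-1(10)-en-8-one
Product: 12 (4S,5S,7R)-11-hydroxyguai-1(10)-en-8-one
Conditions: SmI2 (2.5 equiv), THF/MeOH, −78 °C
Reagents that add atoms: none
Why: SmI2 reduction of an α,β-epoxy ketone, in which electron transfer to the C8 carbonyl, cleavage of the C7–O bond and a second electron transfer give the enolate of trivalent samarium with the oxygen left on C11; methanol should protonate C7 on the face of H5, away from the cyclopentane carbon C4, placing the CMe2OH chain pseudo-equatorial and 1,3-cis to C4 (7R in this compound), which is also expected to be the more stable epimer, while the low temperature and absence of base suppress retro-aldol cleavage and alkene migration.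

**Step 11**
Reactants: 12 (4S,5S,7R)-11-hydroxyguai-1(10)-en-8-one
Product: 13 (4S,5S,7S,8S)-guai-1(10)-ene-8,11-diol
Conditions: Me4NBH(OAc)3, MeCN/AcOH, −30 → 0 °C
Reagents that add atoms: none
Why: Evans–Saksena hydroxyl-directed reduction, in which the C11 hydroxyl exchanges onto boron and hydride is delivered intramolecularly through a chair six-membered transition state, entering C8 axially so that the C8 hydroxyl ends equatorial and trans to the C7 side chain (8S), with no base present to epimerise C7.

**Step 12**
Reactants: 14 ferulic acid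
Product: 16 (E)-3-[4-(tert-butyldimethylsilyloxy)-3-methoxyphenyl]prop-2-enoic acid, via bis-silylated ferulate 15 (not isolated)
Conditions: TBSCl (2.5 equiv), imidazole, DMF, rt; then AcOH/THF/H2O, rt
Reagents that add atoms: tert-butyldimethylsilyl chloride (TBSCl), CC(C)(C)[Si](C)(C)Cl
Why: Silylation of both acidic hydroxyls followed by selective hydrolysis of the far more labile silyl ester leaves the phenol masked as its aryl silyl ether, so it cannot compete as a nucleophile in the esterification.

**Step 13**
Reactants: 16 (E)-3-[4-(tert-butyldimethylsilyloxy)-3-methoxyphenyl]prop-2-enoic acid; 13 (4S,5S,7S,8S)-guai-1(10)-ene-8,11-diol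
Product: 18 (4S,5S,7S,8S)-11-hydroxyguai-1(10)-en-8-yl (E)-3-[4-(tert-butyldimethylsilyloxy)-3-methoxyphenyl]prop-2-enoate, via mixed anhydride 17 (not isolated)
Conditions: 2,4,6-Cl3C6H2COCl, Et3N, THF, rt; then 13, DMAP, toluene, rt
Reagents that add atoms: none
Why: Yamaguchi esterification, in which DMAP transfers the cinnamoyl group from the mixed anhydride to the secondary C8 hydroxyl with retention at C8, while the tertiary C11 hydroxyl is too hindered to be acylated.

**Step 14**
Reactants: 18 (4S,5S,7S,8S)-11-hydroxyguai-1(10)-en-8-yl (E)-3-[4-(tert-butyldimethylsilyloxy)-3-methoxyphenyl]prop-2-enoate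
Product: 19 (4S,5S,7S,8S)-11-hydroxyguai-1(10)-en-8-yl (E)-3-(4-hydroxy-3-methoxyphenyl)prop-2-enoate (target)
Conditions: Bu4NF, AcOH, THF, 0 °C
Reagents that add atoms: none
Why: Fluoride cleavage of the aryl silyl ether, buffered with acetic acid so that the phenoxide neither hydrolyses nor transesterifies the cinnamate, releases the target without affecting the tertiary alcohol, the tetrasubstituted alkene or any stereocentre.

**Compound list**
1 | germacrone, (1(10)E,4E)-germacra-1(10),4,7(11)-trien-8-one | C/C1=C\CC/C(C)=C/CC(=C(C)C)C(=O)C1 | starting material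
2 | (4R,5R)-4,5-epoxygermacra-1(10)E,7(11)-dien-8-one | C/C1=C\CC[C@@]2(C)O[C@@H]2CC(=C(C)C)C(=O)C1 | intermediate
3 | (4R,5R,8S)-4,5-epoxygermacra-1(10)E,7(11)-dien-8-ol | C/C1=C\CC[C@@]2(C)O[C@@H]2CC(=C(C)C)[C@@H](O)C1 | intermediate
4 | (4R,5R,8S)-8-(tert-butyldimethylsilyloxy)-4,5-epoxygermacra-1(10)E,7(11)-diene (key-step precursor) | C/C1=C\CC[C@@]2(C)O[C@@H]2CC(=C(C)C)[C@@H](O[Si](C)(C)C(C)(C)C)C1 | intermediate
5 | (4R,5R,8S)-8-(tert-butyldimethylsilyloxy)guaia-1(10),7(11)-dien-4-ol (key-step product; 4-OH cis to H5, C15 cis to C6) | CC(C)(C)[Si](C)(C)O[C@H]1CC(C)=C2CC[C@@](C)(O)[C@@H]2CC1=C(C)C | intermediate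
6 | C4 chlorosulfite of 5 | CC(C)(C)[Si](C)(C)O[C@H]1CC(C)=C2CC[C@@](C)(OS(=O)Cl)[C@@H]2CC1=C(C)C | intermediate
7 | (5S,8S)-8-(tert-butyldimethylsilyloxy)guaia-1(10),3,7(11)-triene | CC(C)(C)[Si](C)(C)O[C@H]1CC(C)=C2CC=C(C)[C@@H]2CC1=C(C)C | intermediate
8 | (4S,5S,8S)-8-(tert-butyldimethylsilyloxy)guaia-1(10),7(11)-diene | CC(C)(C)[Si](C)(C)O[C@H]1CC(C)=C2CC[C@H](C)[C@@H]2CC1=C(C)C | intermediate
9 | (4S,5S,8S)-guaia-1(10),7(11)-dien-8-ol | O[C@H]1CC(C)=C2CC[C@H](C)[C@@H]2CC1=C(C)C | intermediate
10 | (4S,5S,7R,8S)-7,11-epoxyguai-1(10)-en-8-ol (epoxide oxygen syn to 8-OH) | O[C@H]1CC(C)=C2CC[C@H](C)[C@@H]2C[C@@]13OC3(C)C | intermediate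
11 | (4S,5S,7S)-7,11-epoxyguai-1(10)-en-8-one | O=C1CC(C)=C2CC[C@H](C)[C@@H]2C[C@@]13OC3(C)C | intermediate
12 | (4S,5S,7R)-11-hydroxyguai-1(10)-en-8-one | O=C1CC(C)=C2CC[C@H](C)[C@@H]2C[C@@H]1C(C)(C)O | intermediate
13 | (4S,5S,7S,8S)-guai-1(10)-ene-8,11-diol | O[C@H]1CC(C)=C2CC[C@H](C)[C@@H]2C[C@@H]1C(C)(C)O | intermediate
14 | ferulic acid, (E)-3-(4-hydroxy-3-methoxyphenyl)prop-2-enoic acid | COc1cc(/C=C/C(=O)O)ccc1O | starting material
15 | tert-butyldimethylsilyl (E)-3-[4-(tert-butyldimethylsilyloxy)-3-methoxyphenyl]prop-2-enoate | COc1cc(/C=C/C(=O)O[Si](C)(C)C(C)(C)C)ccc1O[Si](C)(C)C(C)(C)C | intermediate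
16 | (E)-3-[4-(tert-butyldimethylsilyloxy)-3-methoxyphenyl]prop-2-enoic acid | COc1cc(/C=C/C(=O)O)ccc1O[Si](C)(C)C(C)(C)C | intermediate
17 | mixed anhydride of 16 with 2,4,6-trichlorobenzoic acid | COc1cc(/C=C/C(=O)OC(=O)c2c(Cl)cc(Cl)cc2Cl)ccc1O[Si](C)(C)C(C)(C)C | intermediate
18 | (4S,5S,7S,8S)-11-hydroxyguai-1(10)-en-8-yl (E)-3-[4-(tert-butyldimethylsilyloxy)-3-methoxyphenyl]prop-2-enoate | COc1cc(/C=C/C(=O)O[C@H]2CC(C)=C3CC[C@H](C)[C@@H]3C[C@@H]2C(C)(C)O)ccc1O[Si](C)(C)C(C)(C)C | intermediate
19 | (4S,5S,7S,8S)-11-hydroxyguai-1(10)-en-8-yl (E)-3-(4-hydroxy-3-methoxyphenyl)prop-2-enoate, CNP0241038.1 | COc1cc(/C=C/C(=O)O[C@H]2CC(C)=C3CC[C@H](C)[C@@H]3C[C@@H]2C(C)(C)O)ccc1O | target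

**Step count**
Total: 14 steps. Longest linear sequence: 13 steps (steps 1–11, 13 and 14, from germacrone).

**Steps most likely to fail**

Step 4 (key step). After the C1–C5 bond has formed, the C10 cation may lose a proton from C14 or C9 faster than H1 can align with the empty orbital, and conditions mild enough to keep the silyl ether and the C4 alcohol may not equilibrate the resulting alkene isomers. The fallback separates ring closure from alkene placement. Setting out from 4, the BF3·OEt2 cyclisation is run only until the epoxide is consumed and the product is taken as 5 together with its H1-bearing isomers, 8-(tert-butyldimethylsilyloxy)guaia-7(11),10(14)-dien-4-ol F1 and 8-(tert-butyldimethylsilyloxy)guaia-7(11),9-dien-4-ol F2 (both with H1 cis to H5). The mixture is then heated with PdCl2(MeCN)2 (5 mol%) in benzene at 60 °C, a metal-catalysed alkene isomerisation that should run to the most substituted position, the tetrasubstituted C1=C10 alkene. The route is rejoined at 5.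

Step 5. The chlorosulfite may ionise at C4 and lose the allylic H5 to give the conjugated 1(10),4-diene, or be substituted by chloride, instead of undergoing anti elimination toward C3; the trisubstituted alkene may also hydrogenate slowly in step 6. The fallback replaces the elimination–hydrogenation pair by a radical deoxygenation. Setting out from 5, acylation with methyl chlorooxoacetate (DMAP, pyridine, CH2Cl2) gives (4R,5R,8S)-8-(tert-butyldimethylsilyloxy)guaia-1(10),7(11)-dien-4-yl methyl oxalate F3. Treatment with Bu3SnH and AIBN in refluxing toluene (Barton–McCombie-type deoxygenation of a tertiary oxalate) generates the C4 radical, which should take hydrogen on the face of H5, away from C6. Closure of this radical onto C1=C10 would need a bicyclo[2.1.0] ring and is not expected. The route is rejoined at 8, bypassing steps 5 and 6.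

Step 11. Hydride may attack C8 without direction from the C11 hydroxyl, from the face that leaves the C8 hydroxyl cis to the C7 side chain. The fallback sets C8 by inversion in the ester-forming step. Setting out from 12, reduction with LiBH(s-Bu)3 in THF at −78 °C (equatorial attack by a bulky hydride) is used deliberately to make the cis diol, (4S,5S,7S,8R)-guai-1(10)-ene-8,11-diol F4. Mitsunobu esterification of F4 with acid 16 (PPh3, diisopropyl azodicarboxylate, THF, 0 °C → rt) then acylates the secondary C8 hydroxyl with inversion, the tertiary C11 hydroxyl staying free. The route is rejoined at 18, bypassing step 13.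

**Further compounds**
F1 | step 4 | 8-(tert-butyldimethylsilyloxy)guaia-7(11),10(14)-dien-4-ol (H1 cis to H5; C4, C5, C8 as in 5) | CC(C)(C)[Si](C)(C)O[C@H]1CC(=C)[C@@H]2CC[C@@](C)(O)[C@@H]2CC1=C(C)C
F2 | step 4 | 8-(tert-butyldimethylsilyloxy)guaia-7(11),9-dien-4-ol (H1 cis to H5; C4, C5, C8 as in 5) | CC(C)(C)[Si](C)(C)O[C@H]1C=C(C)[C@@H]2CC[C@@](C)(O)[C@@H]2CC1=C(C)C
F3 | step 5 | (4R,5R,8S)-8-(tert-butyldimethylsilyloxy)guaia-1(10),7(11)-dien-4-yl methyl oxalate | CC(C)(C)[Si](C)(C)O[C@H]1CC(C)=C2CC[C@@](C)(OC(=O)C(=O)OC)[C@@H]2CC1=C(C)C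
F4 | step 11 | (4S,5S,7S,8R)-guai-1(10)-ene-8,11-diol | O[C@@H]1CC(C)=C2CC[C@H](C)[C@@H]2C[C@@H]1C(C)(C)O
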